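## Structural features

The target is a benzotropolone, a 5H-benzo[7]annulen-5-one with hydroxyls at C3, C4 and C6. It carries two flavan-type chromans: chroman B on the benzo ring at C2 and chroman A on the seven-membered ring at C8. Each chroman has a 5,7-dihydroxylated benzo ring and two adjacent stereocentres, the benzylic C2 (bonded to the ring oxygen and to the benzotropolone) and the carbinol C3. Read from the structure, chroman A is (2R,3R), 2,3-cis, with its 3-oxygen esterified by a galloyl group; chroman B is (2S,3R), 2,3-trans, with a free 3-hydroxyl. The two stereo-pairs are separated by the flat benzotropolone, so each has to be set by reagent control. Fragile elements are the ten phenolic or tropolone hydroxyls and one secondary alcohol, the reducible and nucleophile-sensitive tropolone, the base-labile gallate, and the benzylic C2–O bonds of the chromans, which can ionize under strong acid. The real difficulty is the unsymmetrical 2,8-disubstituted, 3,4,6-trioxygenated benzotropolone whose two chromans differ in relative configuration and in acylation. The key step exploits that C4 of chroman A is a methylene between oxygenated C3 and C4a of a symmetric 3,5-dioxygenated phenyl ether, so that cutting C4–C4a leaves an aryl ether of an oxiranyl carbinol with C2 and C3 already in place.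

## Logic of the disconnections

34 ⇒ 33. The eleven O–benzyl bonds are cut last. One protecting group for every hydroxyl gives a single final operation; the forward step must be non-reductive (tropolone) and must spare the ester.

33 ⇒ 31 + 32. The ester C–O bond at C3 of chroman A is cut. 31 has exactly one free hydroxyl, so the acylation needs no selectivity beyond tolerating an axial secondary alcohol.

31 ⇒ 30. The C4–C4a bond of chroman A is cut (key step). The pyran ring is traded for an oxirane and an aryl ether whose two stereocentres are already those of the product. The forward step must open the oxirane at its terminal carbon only.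

30 ⇒ 29 + 7. The aryl ether C–O bond at the future C2 is cut. A 2,3-cis chroman needs the threo ether, which an SN2 etherification with inversion delivers from the erythro epoxy alcohol; the forward step must be a clean inversion at a hindered carbinol.

29 ⇒ 28 ⇒ 26 + 27. The oxirane oxygen is removed and then the vinyl–carbinol C–C bond is cut. A tartrate-controlled epoxidation sorts the two carbinol epimers of 28 and sets both centres of chroman A at once. The cost is that at most half of 28 is used directly, and the vinyl nucleophile must choose the formyl group over the tropone.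

26 ⇒ 25 ⇒ 24 ⇒ 22. The formyl group is taken back to a silyl-protected hydroxymethyl group and the C6=C7 double bond to a β-hydroxy ketone. The tropone then arises by a simple dehydration, with no oxidation of the ring required.

22 ⇒ 21. The C8=C9 double bond is cut. The seven-membered ring becomes an acyclic diene with a styrene and a 1,1-disubstituted alkene; the forward metathesis must form a trisubstituted alkene.

21 ⇒ 16 + 19, and 19 ⇒ 18 ⇒ 17. The C6–C7 bond is cut as an aldol bond. 19 brings C7, C8 and the masked formyl carbon in one piece; its two new stereocentres need no control because both become sp2.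

16 ⇒ 15 ⇒ 12 + 13. The vinyl–arene bond at C9a and the acyl–arene bond at C4a are cut. The bromine of 12 serves twice: it acidifies the neighbouring ring hydrogen for metalation and acylation, then leaves in the cross-coupling.

12 ⇒ 11 ⇒ 10. The 3-O-benzyl bond and then the C4–C4a bond of chroman B are cut. The same oxirane–arene closure is rehearsed on a simple substrate; a 2,3-trans chroman requires the erythro ether.

10 ⇒ 8 ⇒ 6 + 7. The oxirane is reopened to a 1,2-diol and the aryl ether C–O bond at the benzylic carbon is cut. The erythro ether follows from an anti opening of a trans-epoxy alcohol, so no resolution is needed; the forward step must open the benzylic carbon selectively.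

6 ⇒ 5 ⇒ 4 ⇒ 3 ⇒ 2 ⇒ 1. The oxirane oxygen, the allylic alcohol, the two-carbon extension and the benzyl groups are removed in turn. This leads back to a commercial bromosalicylaldehyde whose substituents map onto C2 (formyl), C3 and C4 (oxygens) and C9a (bromine) of the benzotropolone.

## Other disconnections considered

Alternative 1: The cut is C7–C8 and C8–C9, with C8 inserted as a carbene carbon into a six-membered carbocycle. In the forward sense the styrenic double bond of the dihydronaphthalene cis-diol acetonide A1 would take up dibromocarbene (CHBr3, aqueous NaOH, phase-transfer catalyst) to give the gem-dibromocyclopropane A2. Electrocyclic opening with loss of bromide, release of the diol and oxidation would then give a benzotropolone that keeps a bromine at C8.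
- In favour: the carbene chemistry is cheap and scalable, and the positions of C5, C6 and C8 are fixed by the bicyclic precursor. A bromide at C8 is a more general handle than the hydroxymethyl arm carried through steps 14 to 18; on this point the alternative is the better.
- Against: a pentasubstituted 1,2-dihydronaphthalene cis-diol has to be made first. Four sp3 centres are created and erased. The diol must be oxidized and the tropolone oxygen benzylated with possible site ambiguity. The masked formyl group at C2 would force chroman B to be built after the tropolone, where ester reductions are not tolerated.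
- Comparison: the alternative replaces only steps 10 to 16 and leaves the closure of chroman A untouched. On stereochemistry the two are equal, since neither ring construction sets a lasting centre. On mechanism the carbene addition is at least as dependable as the metathesis of step 15. On step count it is judged longer.

Alternative 2: The cut is C7=C8 with both chromans already attached. In the forward sense the diene A3 would be closed with RuCl2(=CHPh)(H2IMes)(PCy3), the second-generation Grubbs catalyst, to the dihydrobenzotropolone A4. Oxidation of the α-hydroxy ketone to the 5,6-dione and tautomerization would give the tropolone.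
- In favour: it is more convergent than the chosen plan, because chroman A arrives as a finished gallate and the longest linear sequence would be shorter; on this point it is the better. The ring-closing reaction is of the same class as step 15, so on mechanism the two are equal.
- Against: the 1,1-disubstituted alkene carries a fully substituted chroman next to a gallate, so a hindered trisubstituted alkene must form. The doubly activated C9 methylene and the allylic, oxygen-bearing C2 of chroman A invite isomerization and epimerization. Oxidation and aromatization would have to be done late, in the presence of eleven benzyl ethers and two chromans. The fragment with C2 of chroman A on an alkene carbon needs its own asymmetric synthesis.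
- Comparison: the chosen plan does its metathesis early on a simple diene and closes chroman A last on an electron-poor, configurationally safe benzotropolone; the alternative concentrates its risk in the final steps.

Alternative 3: The cut is C6–C7, C8–C9 and the bond from C6 to the former formyl oxygen. In the forward sense Rh2(OAc)4 would decompose the ortho-formyl diazoketone A5, the carbenoid would be captured by the formyl oxygen, and the resulting dipole would add across the alkyne A6 to give the oxygen-bridged cycloadduct A7. Acid-induced opening of the bridge would give the tropolone.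
- In favour: one step builds the seven-membered ring and delivers the C6 oxygen at the correct oxidation level. No dehydration or oxidation of the ring is needed, so on redox economy it is better than the chosen plan, and it is as convergent as Alternative 2.
- Against: the orientation of the dipole addition, which must place the chroman on C8 and not C7, is governed by orbital coefficients and is not secured by the substrate. The propargylic, oxygen-bearing C2 of A6 can ionize or react with the carbenoid. The ortho-formyl diazoketone is prone to cyclize on its own. The bridge opening needs acid in the presence of both chromans, and A6 has no aryl group at C2 to support a standard flavan synthesis.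
- Comparison: on step count the core could be the shortest of all. On mechanism and control of regiochemistry the chosen plan is safer, because every bond of the ring is formed at a site fixed by the substrate.

Key step: step 22

Remark on the chemistry: the tropolone is carried as its 6-O-benzyl 5-oxo form (the 5-hydroxy-6-one and 6-hydroxy-5-one forms of the free tropolone are one compound), and 13, tributyl(vinyl)stannane and both enantiomers of diisopropyl tartrate are taken as purchasable.

## Steps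

Step 1
Reactants: 1 5-bromo-2-hydroxy-3-methoxybenzaldehyde
Product: 2 5-bromo-2,3-dihydroxybenzaldehyde
Conditions: BBr3, CH2Cl2, −78 °C → rt; then H2O
Reagents that add atoms: none
Why: Lewis-acid ether cleavage: boron binds the methoxy oxygen and bromide removes the methyl group by SN2, while the aldehyde is held as a borate chelate and released on work-up.

Step 2
Reactants: 2 5-bromo-2,3-dihydroxybenzaldehyde
Product: 3 2,3-bis(benzyloxy)-5-bromobenzaldehyde
Conditions: BnBr, K2CO3, DMF, 60 °C
Reagents that add atoms: benzyl bromide, BrCc1ccccc1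
Why: Williamson ether synthesis on both phenoxides; benzyl is used on every oxygen so that one final deprotection suffices.

Step 3
Reactants: 3 2,3-bis(benzyloxy)-5-bromobenzaldehyde
Product: 4 ethyl (2E)-3-[2,3-bis(benzyloxy)-5-bromophenyl]prop-2-enoate
Conditions: (EtO)2P(O)CH2CO2Et, NaH, THF, 0 °C → rt
Reagents that add atoms: triethyl phosphonoacetate, CCOC(=O)CP(=O)(OCC)OCC
Why: Horner–Wadsworth–Emmons olefination; the stabilized phosphonate anion should give the E-enoate.

Step 4
Reactants: 4 ethyl (2E)-3-[2,3-bis(benzyloxy)-5-bromophenyl]prop-2-enoate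
Product: 5 (2E)-3-[2,3-bis(benzyloxy)-5-bromophenyl]prop-2-en-1-ol
Conditions: iBu2AlH, CH2Cl2, −78 °C; aq. KNaC4H4O6
Reagents that add atoms: none
Why: 1,2-reduction of the enoate to the allylic alcohol by the aluminium hydride at low temperature; the aryl bromide and benzyl ethers are inert.

Step 5
Reactants: 5 (2E)-3-[2,3-bis(benzyloxy)-5-bromophenyl]prop-2-en-1-ol
Product: 6 [(2R,3R)-3-[2,3-bis(benzyloxy)-5-bromophenyl]oxiran-2-yl]methanol
Conditions: Ti(OiPr)4 (10 mol %), D-(−)-diisopropyl tartrate (13 mol %), t-BuOOH, 4 Å molecular sieves, CH2Cl2, −20 °C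
Reagents that add atoms: tert-butyl hydroperoxide, CC(C)(C)OO
Why: Sharpless asymmetric epoxidation of an E-allylic alcohol; the D-(−)-tartrate ligand directs oxygen to the face that gives the (2R,3R)-epoxy alcohol, and C2 of 6 becomes C3 of chroman B.

Step 6
Reactants: 6 [(2R,3R)-3-[2,3-bis(benzyloxy)-5-bromophenyl]oxiran-2-yl]methanol; 7 3,5-bis(benzyloxy)phenol
Product: 8 (2R,3S)-3-[3,5-bis(benzyloxy)phenoxy]-3-[2,3-bis(benzyloxy)-5-bromophenyl]propane-1,2-diol
Conditions: NaOH, Bu4NBr (cat.), dioxane/H2O, 70 °C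
Reagents that add atoms: none
Why: Base-mediated SN2 opening of a 3-aryl-2,3-epoxy alcohol by a phenoxide at the benzylic carbon; inversion there turns (R) into (S), the future C2 of chroman B, and gives the erythro aryl ether.

Step 7
Reactants: 8 (2R,3S)-3-[3,5-bis(benzyloxy)phenoxy]-3-[2,3-bis(benzyloxy)-5-bromophenyl]propane-1,2-diol
Product: 10 (2R)-2-[(S)-[3,5-bis(benzyloxy)phenoxy][2,3-bis(benzyloxy)-5-bromophenyl]methyl]oxirane, via primary tosylate 9 (not isolated)
Conditions: NaH, N-tosylimidazole, THF, 0 °C → rt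
Reagents that add atoms: none
Why: Selective sulfonylation of the primary hydroxyl followed by intramolecular Williamson closure; the secondary C–O bond is not broken, so its configuration is retained.

Step 8
Reactants: 10 (2R)-2-[(S)-[3,5-bis(benzyloxy)phenoxy][2,3-bis(benzyloxy)-5-bromophenyl]methyl]oxirane
Product: 11 (2S,3R)-5,7-bis(benzyloxy)-2-[2,3-bis(benzyloxy)-5-bromophenyl]chroman-3-ol
Conditions: BF3·OEt2 (cat.), (CF3)2CHOH/CH2Cl2, −20 → 0 °C, high dilution
Reagents that add atoms: none
Why: Intramolecular Friedel–Crafts opening of the oxirane at its terminal carbon (6-endo), the same reaction type as the key step on a simple substrate; no stereocentre is touched, so the erythro ether appears as the 2,3-trans chroman.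

Step 9
Reactants: 11 (2S,3R)-5,7-bis(benzyloxy)-2-[2,3-bis(benzyloxy)-5-bromophenyl]chroman-3-ol
Product: 12 (2S,3R)-3,5,7-tris(benzyloxy)-2-[2,3-bis(benzyloxy)-5-bromophenyl]chroman
Conditions: NaH, BnBr, Bu4NI (cat.), DMF, 0 °C → rt
Reagents that add atoms: benzyl bromide, BrCc1ccccc1
Why: Williamson O-benzylation of the secondary alcohol; it masks the 3-hydroxyl of chroman B so that later only chroman A offers a free hydroxyl for the gallate.

Step 10
Reactants: 12 (2S,3R)-3,5,7-tris(benzyloxy)-2-[2,3-bis(benzyloxy)-5-bromophenyl]chroman; 13 2-(benzyloxy)-N-methoxy-N-methylacetamide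
Product: 15 2-(benzyloxy)-1-[2,3-bis(benzyloxy)-6-bromo-4-[(2S,3R)-3,5,7-tris(benzyloxy)chroman-2-yl]phenyl]ethan-1-one, via aryllithium 14 (not isolated)
Conditions: LiN(iPr)2, THF, −78 °C; then 13, −78 °C; aq. NH4Cl
Reagents that add atoms: none
Why: Directed ortho-metalation: the ring hydrogen flanked by bromine and a benzyloxy group is the most acidic C–H and is removed by the amide base at −78 °C; the aryllithium is acylated by the Weinreb amide, whose chelated tetrahedral adduct prevents over-addition.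

Step 11
Reactants: 15 2-(benzyloxy)-1-[2,3-bis(benzyloxy)-6-bromo-4-[(2S,3R)-3,5,7-tris(benzyloxy)chroman-2-yl]phenyl]ethan-1-one
Product: 16 2-(benzyloxy)-1-[2,3-bis(benzyloxy)-6-ethenyl-4-[(2S,3R)-3,5,7-tris(benzyloxy)chroman-2-yl]phenyl]ethan-1-one
Conditions: CH2=CHSnBu3, Pd(PPh3)4 (5 mol %), toluene, 100 °C
Reagents that add atoms: tributyl(vinyl)stannane, C=C[Sn](CCCC)(CCCC)CCCC
Why: Stille cross-coupling of the aryl bromide; the neutral conditions spare the enolizable α-benzyloxy ketone.

Step 12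
Reactants: 17 2-methylidenepropane-1,3-diol
Product: 18 2-[(tert-butyldimethylsilyloxy)methyl]prop-2-en-1-ol
Conditions: NaH (1 equiv), THF, 0 °C; then TBSCl
Reagents that add atoms: tert-butyldimethylsilyl chloride, CC(C)(C)[Si](C)(C)Cl
Why: Monosilylation of a symmetrical diol through its sparingly soluble monosodium alkoxide, which should favour the mono-ether.

Step 13
Reactants: 18 2-[(tert-butyldimethylsilyloxy)methyl]prop-2-en-1-ol
Product: 19 2-[(tert-butyldimethylsilyloxy)methyl]prop-2-enal
Conditions: MnO2, CH2Cl2, rt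
Reagents that add atoms: none
Why: Selective oxidation of an allylic alcohol to the enal by MnO2; the silyl ether is untouched.

Step 14
Reactants: 16 2-(benzyloxy)-1-[2,3-bis(benzyloxy)-6-ethenyl-4-[(2S,3R)-3,5,7-tris(benzyloxy)chroman-2-yl]phenyl]ethan-1-one; 19 2-[(tert-butyldimethylsilyloxy)methyl]prop-2-enal
Product: 21 aldol adduct 2-(benzyloxy)-1-[2,3-bis(benzyloxy)-6-ethenyl-4-[(2S,3R)-3,5,7-tris(benzyloxy)chroman-2-yl]phenyl]-3-hydroxy-4-[(tert-butyldimethylsilyloxy)methyl]pent-4-en-1-one (diastereomers at C2 and C3 of the chain), via lithium enolate 20 (not isolated)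
Conditions: LiN(iPr)2, THF, −78 °C; then 19; AcOH, −78 °C
Reagents that add atoms: none
Why: Aldol addition of a lithium enolate, which adds 1,2 to the enal at low temperature and forms the C6–C7 bond; the two new stereocentres are left uncontrolled because both become sp2 in step 16.

Step 15
Reactants: 21 aldol adduct (diastereomer mixture)
Product: 22 3,4,6-tris(benzyloxy)-8-[(tert-butyldimethylsilyloxy)methyl]-7-hydroxy-2-[(2S,3R)-3,5,7-tris(benzyloxy)chroman-2-yl]-6,7-dihydro-5H-benzo[7]annulen-5-one (diastereomers at C6 and C7)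
Conditions: RuCl2(=CHPh)(H2IMes)(PCy3) (second-generation Grubbs catalyst, 10 mol %), toluene, 80 °C, 2 mM
Reagents that add atoms: none
Why: Ring-closing olefin metathesis between the styrene and the 1,1-disubstituted alkene; it forms the trisubstituted C8=C9 bond and the seven-membered ring and is driven by loss of ethene.

Step 16
Reactants: 22 3,4,6-tris(benzyloxy)-8-[(tert-butyldimethylsilyloxy)methyl]-7-hydroxy-2-[(2S,3R)-3,5,7-tris(benzyloxy)chroman-2-yl]-6,7-dihydro-5H-benzo[7]annulen-5-one
Product: 24 3,4,6-tris(benzyloxy)-8-[(tert-butyldimethylsilyloxy)methyl]-2-[(2S,3R)-3,5,7-tris(benzyloxy)chroman-2-yl]-5H-benzo[7]annulen-5-one, via C7 mesylate 23 (not isolated)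
Conditions: MsCl, Et3N, CH2Cl2, 0 °C → rt
Reagents that add atoms: none
Why: Sulfonylation and E1cB elimination of the β-hydroxy ketone (C6–H is α to the ketone); the product is the fully conjugated benzotropone, whose stabilization drives the elimination, and all diastereomers converge.

Step 17
Reactants: 24 3,4,6-tris(benzyloxy)-8-[(tert-butyldimethylsilyloxy)methyl]-2-[(2S,3R)-3,5,7-tris(benzyloxy)chroman-2-yl]-5H-benzo[7]annulen-5-one
Product: 25 3,4,6-tris(benzyloxy)-8-(hydroxymethyl)-2-[(2S,3R)-3,5,7-tris(benzyloxy)chroman-2-yl]-5H-benzo[7]annulen-5-one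
Conditions: HF·pyridine, THF, 0 °C → rt
Reagents that add atoms: none
Why: Fluoride-mediated cleavage of the primary silyl ether; the buffered acidic reagent avoids basic conditions on the tropone.

Step 18
Reactants: 25 3,4,6-tris(benzyloxy)-8-(hydroxymethyl)-2-[(2S,3R)-3,5,7-tris(benzyloxy)chroman-2-yl]-5H-benzo[7]annulen-5-one
Product: 26 3,4,6-tris(benzyloxy)-5-oxo-2-[(2S,3R)-3,5,7-tris(benzyloxy)chroman-2-yl]-5H-benzo[7]annulene-8-carbaldehyde
Conditions: MnO2, CH2Cl2, rt
Reagents that add atoms: none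
Why: MnO2 oxidation of a primary alcohol on an sp2 ring carbon (allylic type) to the aldehyde without over-oxidation.

Step 19
Reactants: 26 3,4,6-tris(benzyloxy)-5-oxo-2-[(2S,3R)-3,5,7-tris(benzyloxy)chroman-2-yl]-5H-benzo[7]annulene-8-carbaldehyde; 27 vinylmagnesium bromide
Product: 28 3,4,6-tris(benzyloxy)-8-(1-hydroxyprop-2-en-1-yl)-2-[(2S,3R)-3,5,7-tris(benzyloxy)chroman-2-yl]-5H-benzo[7]annulen-5-one (both carbinol epimers)
Conditions: CH2=CHMgBr (1.1 equiv), THF, −78 °C; aq. NH4Cl
Reagents that add atoms: none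
Why: Grignard 1,2-addition; at −78 °C the formyl group should be far more electrophilic than the cross-conjugated tropone carbonyl. The new carbinol centre forms without control and is sorted in step 20.

Step 20
Reactants: 28 3,4,6-tris(benzyloxy)-8-(1-hydroxyprop-2-en-1-yl)-2-[(2S,3R)-3,5,7-tris(benzyloxy)chroman-2-yl]-5H-benzo[7]annulen-5-one (both carbinol epimers)
Product: 29 3,4,6-tris(benzyloxy)-8-[(S)-hydroxy[(2R)-oxiran-2-yl]methyl]-2-[(2S,3R)-3,5,7-tris(benzyloxy)chroman-2-yl]-5H-benzo[7]annulen-5-one (erythro)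
Conditions: Ti(OiPr)4 (1.0 equiv), L-(+)-diisopropyl tartrate (1.2 equiv), t-BuOOH (0.6 equiv), 4 Å molecular sieves, CH2Cl2, −20 °C
Reagents that add atoms: tert-butyl hydroperoxide, CC(C)(C)OO
Why: Sharpless kinetic resolution: with the L-(+)-tartrate ligand the (R)-carbinol epimer of 28 should be epoxidized much faster and give the erythro epoxy alcohol, with (R) at the oxirane carbon that becomes C3 of chroman A; the other epimer is separated by chromatography.

Step 21
Reactants: 29 3,4,6-tris(benzyloxy)-8-[(S)-hydroxy[(2R)-oxiran-2-yl]methyl]-2-[(2S,3R)-3,5,7-tris(benzyloxy)chroman-2-yl]-5H-benzo[7]annulen-5-one; 7 3,5-bis(benzyloxy)phenol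
Product: 30 3,4,6-tris(benzyloxy)-8-[(R)-[3,5-bis(benzyloxy)phenoxy][(2R)-oxiran-2-yl]methyl]-2-[(2S,3R)-3,5,7-tris(benzyloxy)chroman-2-yl]-5H-benzo[7]annulen-5-one (threo)
Conditions: PPh3, iPrO2CN=NCO2iPr, toluene, 0 °C → rt
Reagents that add atoms: none
Why: Mitsunobu etherification; SN2 displacement of the oxyphosphonium group by the phenoxide inverts the carbinol carbon and turns the erythro alcohol into the threo ether, (R) at the future C2 of chroman A. The electron-poor tropone ring disfavours ionization, so inversion should be clean.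

Step 22
Reactants: 30 3,4,6-tris(benzyloxy)-8-[(R)-[3,5-bis(benzyloxy)phenoxy][(2R)-oxiran-2-yl]methyl]-2-[(2S,3R)-3,5,7-tris(benzyloxy)chroman-2-yl]-5H-benzo[7]annulen-5-one
Product: 31 3,4,6-tris(benzyloxy)-8-[(2R,3R)-5,7-bis(benzyloxy)-3-hydroxychroman-2-yl]-2-[(2S,3R)-3,5,7-tris(benzyloxy)chroman-2-yl]-5H-benzo[7]annulen-5-one
Conditions: BF3·OEt2 (2.2 equiv), (CF3)2CHOH/CH2Cl2, −30 → 0 °C, 2 mM; Et3N quench
Reagents that add atoms: none
Why: This is an intramolecular Friedel–Crafts alkylation by an oxirane (epoxide–arene cyclization of an aryl glycidyl-type ether), a known way to chroman-3-ols. The first equivalent of BF3 is expected to be bound by the basic tropone oxygen; the second, together with the hydrogen-bond-donating solvent, polarizes the terminal C–O bond of the oxirane. An ortho carbon of the 3,5-bis(benzyloxy)phenyl ether then attacks the CH2 terminus in an SN2-like manner, the σ-complex loses a proton, and the oxirane oxygen stays on C3 as the free hydroxyl. The bond made is C4–C4a and the ring closed is the pyran ring of chroman A, in the 6-endo mode with respect to the oxirane. No stereocentre is created or touched because the new bond ends at a methylene carbon: C2 (R, from the inversion of step 21) and C3 (R, from the tartrate-controlled epoxidation of step 20) are carried over, and the threo ether becomes the 2,3-cis chroman. Arene regiochemistry needs no control, since the two ortho positions are equivalent and the third activated position cannot reach the oxirane. The selectivity that is needed, 6-endo over 5-exo attack at the internal oxirane carbon, rests on the unhindered primary terminus and on the internal carbon being secondary and flanked by the aryloxy-bearing carbon, whose oxygen and boron-complexed tropone ring disfavour charge build-up there. High dilution and low temperature are used to suppress intermolecular alkylation and benzyl transfer.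

Step 23
Reactants: 31 3,4,6-tris(benzyloxy)-8-[(2R,3R)-5,7-bis(benzyloxy)-3-hydroxychroman-2-yl]-2-[(2S,3R)-3,5,7-tris(benzyloxy)chroman-2-yl]-5H-benzo[7]annulen-5-one; 32 3,4,5-tris(benzyloxy)benzoic acid
Product: 33 (2R,3R)-5,7-bis(benzyloxy)-2-[3,4,6-tris(benzyloxy)-5-oxo-2-[(2S,3R)-3,5,7-tris(benzyloxy)chroman-2-yl]-5H-benzo[7]annulen-8-yl]chroman-3-yl 3,4,5-tris(benzyloxy)benzoate
Conditions: N-(3-dimethylaminopropyl)-N′-ethylcarbodiimide hydrochloride, 4-(dimethylamino)pyridine, CH2Cl2, rt
Reagents that add atoms: none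
Why: Steglich esterification; the only free hydroxyl is the 3-hydroxyl of chroman A, and acyl transfer through the acylpyridinium species copes with its axial position.

Step 24
Reactants: 33 (2R,3R)-5,7-bis(benzyloxy)-2-[3,4,6-tris(benzyloxy)-5-oxo-2-[(2S,3R)-3,5,7-tris(benzyloxy)chroman-2-yl]-5H-benzo[7]annulen-8-yl]chroman-3-yl 3,4,5-tris(benzyloxy)benzoate
Product: 34 (2R,3R)-5,7-dihydroxy-2-[3,4,6-trihydroxy-5-oxo-2-[(2S,3R)-3,5,7-trihydroxychroman-2-yl]-5H-benzo[7]annulen-8-yl]chroman-3-yl 3,4,5-trihydroxybenzoate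
Conditions: BCl3, C6HMe5, CH2Cl2, −78 °C; MeOH quench
Reagents that add atoms: none
Why: Lewis-acid debenzylation with pentamethylbenzene as a non-basic benzyl-cation scavenger; the method is non-reductive, so the tropolone and the gallate ester should survive while all eleven benzyl ethers are cleaved.

## Compound list

1 | 5-bromo-2-hydroxy-3-methoxybenzaldehyde | COc1cc(Br)cc(C=O)c1O | starting material
2 | 5-bromo-2,3-dihydroxybenzaldehyde | Oc1cc(Br)cc(C=O)c1O | intermediate
3 | 2,3-bis(benzyloxy)-5-bromobenzaldehyde | O=Cc1cc(Br)cc(OCc2ccccc2)c1OCc1ccccc1 | intermediate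
4 | ethyl (2E)-3-[2,3-bis(benzyloxy)-5-bromophenyl]prop-2-enoate | CCOC(=O)/C=C/c1cc(Br)cc(OCc2ccccc2)c1OCc1ccccc1 | intermediate
5 | (2E)-3-[2,3-bis(benzyloxy)-5-bromophenyl]prop-2-en-1-ol | OC/C=C/c1cc(Br)cc(OCc2ccccc2)c1OCc1ccccc1 | intermediate
6 | [(2R,3R)-3-[2,3-bis(benzyloxy)-5-bromophenyl]oxiran-2-yl]methanol | OC[C@H]1O[C@@H]1c1cc(Br)cc(OCc2ccccc2)c1OCc1ccccc1 | intermediate
7 | 3,5-bis(benzyloxy)phenol | Oc1cc(OCc2ccccc2)cc(OCc2ccccc2)c1 | starting material
8 | (2R,3S)-3-[3,5-bis(benzyloxy)phenoxy]-3-[2,3-bis(benzyloxy)-5-bromophenyl]propane-1,2-diol | OC[C@@H](O)[C@@H](Oc1cc(OCc2ccccc2)cc(OCc2ccccc2)c1)c1cc(Br)cc(OCc2ccccc2)c1OCc1ccccc1 | intermediate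
9 | (2R,3S)-3-[3,5-bis(benzyloxy)phenoxy]-3-[2,3-bis(benzyloxy)-5-bromophenyl]-2-hydroxypropyl 4-methylbenzenesulfonate | Cc1ccc(cc1)S(=O)(=O)OC[C@@H](O)[C@@H](Oc1cc(OCc2ccccc2)cc(OCc2ccccc2)c1)c1cc(Br)cc(OCc2ccccc2)c1OCc1ccccc1 | intermediate (not isolated)
10 | (2R)-2-[(S)-[3,5-bis(benzyloxy)phenoxy][2,3-bis(benzyloxy)-5-bromophenyl]methyl]oxirane (erythro) | c1c(OCc2ccccc2)cc(OCc2ccccc2)cc1O[C@@H](c1cc(Br)cc(OCc2ccccc2)c1OCc1ccccc1)[C@H]1CO1 | intermediate
11 | (2S,3R)-5,7-bis(benzyloxy)-2-[2,3-bis(benzyloxy)-5-bromophenyl]chroman-3-ol (2,3-trans) | Brc1cc([C@@H]2Oc3cc(OCc4ccccc4)cc(OCc4ccccc4)c3C[C@H]2O)c(OCc2ccccc2)c(OCc2ccccc2)c1 | intermediate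
12 | (2S,3R)-3,5,7-tris(benzyloxy)-2-[2,3-bis(benzyloxy)-5-bromophenyl]chroman | Brc1cc([C@@H]2Oc3cc(OCc4ccccc4)cc(OCc4ccccc4)c3C[C@H]2OCc2ccccc2)c(OCc2ccccc2)c(OCc2ccccc2)c1 | intermediate
13 | 2-(benzyloxy)-N-methoxy-N-methylacetamide | CON(C)C(=O)COCc1ccccc1 | starting material
14 | [2,3-bis(benzyloxy)-6-bromo-4-[(2S,3R)-3,5,7-tris(benzyloxy)chroman-2-yl]phenyl]lithium | Brc1cc([C@@H]2Oc3cc(OCc4ccccc4)cc(OCc4ccccc4)c3C[C@H]2OCc2ccccc2)c(OCc2ccccc2)c(OCc2ccccc2)c1[Li] | intermediate (not isolated)
15 | 2-(benzyloxy)-1-[2,3-bis(benzyloxy)-6-bromo-4-[(2S,3R)-3,5,7-tris(benzyloxy)chroman-2-yl]phenyl]ethan-1-one | Brc1cc([C@@H]2Oc3cc(OCc4ccccc4)cc(OCc4ccccc4)c3C[C@H]2OCc2ccccc2)c(OCc2ccccc2)c(OCc2ccccc2)c1C(=O)COCc1ccccc1 | intermediate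
16 | 2-(benzyloxy)-1-[2,3-bis(benzyloxy)-6-ethenyl-4-[(2S,3R)-3,5,7-tris(benzyloxy)chroman-2-yl]phenyl]ethan-1-one | C=Cc1cc([C@@H]2Oc3cc(OCc4ccccc4)cc(OCc4ccccc4)c3C[C@H]2OCc2ccccc2)c(OCc2ccccc2)c(OCc2ccccc2)c1C(=O)COCc1ccccc1 | intermediate
17 | 2-methylidenepropane-1,3-diol | C=C(CO)CO | starting material
18 | 2-[(tert-butyldimethylsilyloxy)methyl]prop-2-en-1-ol | C=C(CO)CO[Si](C)(C)C(C)(C)C | intermediate
19 | 2-[(tert-butyldimethylsilyloxy)methyl]prop-2-enal | C=C(C=O)CO[Si](C)(C)C(C)(C)C | intermediate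
20 | lithium enolate of 16 | C=Cc1cc([C@@H]2Oc3cc(OCc4ccccc4)cc(OCc4ccccc4)c3C[C@H]2OCc2ccccc2)c(OCc2ccccc2)c(OCc2ccccc2)c1C(O[Li])=COCc1ccccc1 | intermediate (not isolated)
21 | 2-(benzyloxy)-1-[2,3-bis(benzyloxy)-6-ethenyl-4-[(2S,3R)-3,5,7-tris(benzyloxy)chroman-2-yl]phenyl]-3-hydroxy-4-[(tert-butyldimethylsilyloxy)methyl]pent-4-en-1-one (diastereomers at chain C2 and C3, removed in step 16) | C=Cc1cc([C@@H]2Oc3cc(OCc4ccccc4)cc(OCc4ccccc4)c3C[C@H]2OCc2ccccc2)c(OCc2ccccc2)c(OCc2ccccc2)c1C(=O)C(OCc1ccccc1)C(O)C(=C)CO[Si](C)(C)C(C)(C)C | intermediate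
22 | 3,4,6-tris(benzyloxy)-8-[(tert-butyldimethylsilyloxy)methyl]-7-hydroxy-2-[(2S,3R)-3,5,7-tris(benzyloxy)chroman-2-yl]-6,7-dihydro-5H-benzo[7]annulen-5-one (diastereomers at C6 and C7, removed in step 16) | O=C1C(OCc2ccccc2)C(O)C(CO[Si](C)(C)C(C)(C)C)=Cc2cc([C@@H]3Oc4cc(OCc5ccccc5)cc(OCc5ccccc5)c4C[C@H]3OCc3ccccc3)c(OCc3ccccc3)c(OCc3ccccc3)c12 | intermediate
23 | 7-methanesulfonate of 22 | O=C1C(OCc2ccccc2)C(OS(C)(=O)=O)C(CO[Si](C)(C)C(C)(C)C)=Cc2cc([C@@H]3Oc4cc(OCc5ccccc5)cc(OCc5ccccc5)c4C[C@H]3OCc3ccccc3)c(OCc3ccccc3)c(OCc3ccccc3)c12 | intermediate (not isolated)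
24 | 3,4,6-tris(benzyloxy)-8-[(tert-butyldimethylsilyloxy)methyl]-2-[(2S,3R)-3,5,7-tris(benzyloxy)chroman-2-yl]-5H-benzo[7]annulen-5-one | CC(C)(C)[Si](C)(C)OCc1cc(OCc2ccccc2)c(=O)c2c(OCc3ccccc3)c(OCc3ccccc3)c([C@@H]3Oc4cc(OCc5ccccc5)cc(OCc5ccccc5)c4C[C@H]3OCc3ccccc3)cc2c1 | intermediate
25 | 3,4,6-tris(benzyloxy)-8-(hydroxymethyl)-2-[(2S,3R)-3,5,7-tris(benzyloxy)chroman-2-yl]-5H-benzo[7]annulen-5-one | OCc1cc(OCc2ccccc2)c(=O)c2c(OCc3ccccc3)c(OCc3ccccc3)c([C@@H]3Oc4cc(OCc5ccccc5)cc(OCc5ccccc5)c4C[C@H]3OCc3ccccc3)cc2c1 | intermediate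
26 | 3,4,6-tris(benzyloxy)-5-oxo-2-[(2S,3R)-3,5,7-tris(benzyloxy)chroman-2-yl]-5H-benzo[7]annulene-8-carbaldehyde | O=Cc1cc(OCc2ccccc2)c(=O)c2c(OCc3ccccc3)c(OCc3ccccc3)c([C@@H]3Oc4cc(OCc5ccccc5)cc(OCc5ccccc5)c4C[C@H]3OCc3ccccc3)cc2c1 | intermediate
27 | vinylmagnesium bromide | C=C[Mg]Br | starting material
28 | 3,4,6-tris(benzyloxy)-8-(1-hydroxyprop-2-en-1-yl)-2-[(2S,3R)-3,5,7-tris(benzyloxy)chroman-2-yl]-5H-benzo[7]annulen-5-one (both carbinol epimers) | C=CC(O)c1cc(OCc2ccccc2)c(=O)c2c(OCc3ccccc3)c(OCc3ccccc3)c([C@@H]3Oc4cc(OCc5ccccc5)cc(OCc5ccccc5)c4C[C@H]3OCc3ccccc3)cc2c1 | intermediate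
29 | 3,4,6-tris(benzyloxy)-8-[(S)-hydroxy[(2R)-oxiran-2-yl]methyl]-2-[(2S,3R)-3,5,7-tris(benzyloxy)chroman-2-yl]-5H-benzo[7]annulen-5-one (erythro) | O[C@@H](c1cc(OCc2ccccc2)c(=O)c2c(OCc3ccccc3)c(OCc3ccccc3)c([C@@H]3Oc4cc(OCc5ccccc5)cc(OCc5ccccc5)c4C[C@H]3OCc3ccccc3)cc2c1)[C@H]1CO1 | intermediate
30 | 3,4,6-tris(benzyloxy)-8-[(R)-[3,5-bis(benzyloxy)phenoxy][(2R)-oxiran-2-yl]methyl]-2-[(2S,3R)-3,5,7-tris(benzyloxy)chroman-2-yl]-5H-benzo[7]annulen-5-one (threo) | c1c(OCc2ccccc2)cc(OCc2ccccc2)cc1O[C@H](c1cc(OCc2ccccc2)c(=O)c2c(OCc3ccccc3)c(OCc3ccccc3)c([C@@H]3Oc4cc(OCc5ccccc5)cc(OCc5ccccc5)c4C[C@H]3OCc3ccccc3)cc2c1)[C@H]1CO1 | intermediate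
31 | 3,4,6-tris(benzyloxy)-8-[(2R,3R)-5,7-bis(benzyloxy)-3-hydroxychroman-2-yl]-2-[(2S,3R)-3,5,7-tris(benzyloxy)chroman-2-yl]-5H-benzo[7]annulen-5-one | O[C@@H]1Cc2c(OCc3ccccc3)cc(OCc3ccccc3)cc2O[C@@H]1c1cc(OCc2ccccc2)c(=O)c2c(OCc3ccccc3)c(OCc3ccccc3)c([C@@H]3Oc4cc(OCc5ccccc5)cc(OCc5ccccc5)c4C[C@H]3OCc3ccccc3)cc2c1 | intermediate
32 | 3,4,5-tris(benzyloxy)benzoic acid | O=C(O)c1cc(OCc2ccccc2)c(OCc2ccccc2)c(OCc2ccccc2)c1 | starting material
33 | (2R,3R)-5,7-bis(benzyloxy)-2-[3,4,6-tris(benzyloxy)-5-oxo-2-[(2S,3R)-3,5,7-tris(benzyloxy)chroman-2-yl]-5H-benzo[7]annulen-8-yl]chroman-3-yl 3,4,5-tris(benzyloxy)benzoate | O=C(O[C@@H]1Cc2c(OCc3ccccc3)cc(OCc3ccccc3)cc2O[C@@H]1c1cc(OCc2ccccc2)c(=O)c2c(OCc3ccccc3)c(OCc3ccccc3)c([C@@H]3Oc4cc(OCc5ccccc5)cc(OCc5ccccc5)c4C[C@H]3OCc3ccccc3)cc2c1)c1cc(OCc2ccccc2)c(OCc2ccccc2)c(OCc2ccccc2)c1 | intermediate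
34 | (2R,3R)-5,7-dihydroxy-2-[3,4,6-trihydroxy-5-oxo-2-[(2S,3R)-3,5,7-trihydroxychroman-2-yl]-5H-benzo[7]annulen-8-yl]chroman-3-yl 3,4,5-trihydroxybenzoate | O=C(O[C@@H]1Cc2c(O)cc(O)cc2O[C@@H]1c1cc(O)c(=O)c2c(O)c(O)c([C@@H]3Oc4cc(O)cc(O)c4C[C@H]3O)cc2c1)c1cc(O)c(O)c(O)c1 | target

## Step count and least certain steps

Total: 24 steps. Longest linear sequence: 22 steps (steps 1 to 11 and 14 to 24); steps 12 and 13 prepare 19 on a side branch.

Step 22 (key step).
- What may go wrong: closure at the internal oxirane carbon to a five-membered ring, alkylation between molecules, and Lewis-acid-induced loss of the benzyl group from the tropolone oxygen (a vinylogous benzyl ester) with transfer of the benzyl cation to an electron-rich ring.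
- Fallback, from 30 back to 31: the oxirane is first opened at its terminal carbon by bromide (LiBr, AcOH, THF) to the bromohydrin 8-[(1R,2S)-1-[3,5-bis(benzyloxy)phenoxy]-3-bromo-2-hydroxypropyl]-3,4,6-tris(benzyloxy)-2-[(2S,3R)-3,5,7-tris(benzyloxy)chroman-2-yl]-5H-benzo[7]annulen-5-one F1. The primary bromide is then used in a silver-assisted intramolecular Friedel–Crafts alkylation (AgOTf, 2,6-di-tert-butylpyridine, CH2Cl2). This can only give the six-membered ring, because the leaving group sits on the terminal carbon, and it needs no boron Lewis acid.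

Step 19.
- What may go wrong: conjugate addition or addition–elimination of the Grignard reagent on the 2-benzyloxytropone ring in competition with addition to the formyl group.
- Fallback, from 26 back to 28: chromium-mediated vinylation (vinyl bromide, CrCl2, catalytic NiCl2, DMF; Nozaki–Hiyama–Kishi reaction). The organochromium species is selective for aldehydes and should leave the tropone alone. No new compound is made.

Step 20.
- What may go wrong: incomplete discrimination between the two carbinol epimers when the tropone oxygen competes for titanium, so that the resolution is slow and the erythro product is contaminated; by design at most half of 28 is converted.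
- Fallback, from 28 back to 29: the carbinol centre is set by reagent control. MnO2 oxidizes 28 to the enone 1-[3,4,6-tris(benzyloxy)-5-oxo-2-[(2S,3R)-3,5,7-tris(benzyloxy)chroman-2-yl]-5H-benzo[7]annulen-8-yl]prop-2-en-1-one F2. Corey–Bakshi–Shibata reduction with the (S)-oxazaborolidine and catecholborane gives the single (R)-carbinol epimer F3. Hydroxyl-directed epoxidation of this single epimer (VO(acac)2, t-BuOOH), which favours the erythro product, then gives 29 without a resolution.
- The unreacted epimer of step 20 can also be returned by Mitsunobu inversion and ester hydrolysis.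

Step 10.
- What may go wrong: metalation at a benzylic CH2 of one of the five benzyl ethers or at the chroman in place of the ring position between bromine and benzyloxy, and loss of LiBr from the aryllithium before it is acylated.
- Fallback, from 3 back to 15: the ring position is functionalized on the simplest substrate and carried as an iodide, so that the late step is a halogen–magnesium exchange and not a deprotonation.
  - 3 is masked in the flask as its α-amino alkoxide (LiN(CH3)CH2CH2N(CH3)2), lithiated with LiN(iPr)2 and quenched with I2 to give 2,3-bis(benzyloxy)-5-bromo-4-iodobenzaldehyde F4.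
  - The conditions of steps 3 to 9 then lead through the enoate F5, the allylic alcohol F6, the epoxy alcohol F7, the diol F8, its primary tosylate F9 (in the flask), the oxiranyl ether F10 and the chromanol F11 to the benzyl ether F12.
  - iPrMgCl·LiCl (THF, −40 °C) exchanges only the iodine to give the arylmagnesium chloride F13, which is acylated by 13 to give 15.

Step 6.
- What may go wrong: Payne rearrangement of the epoxy alcohol under base followed by attack at C1, or attack at C2, giving regioisomeric ethers.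
- Fallback, from 6 back to 8: the primary hydroxyl is silylated (TBSCl, imidazole) to the silyl ether F14, which cannot rearrange. The caesium phenoxide of 7 (Cs2CO3, DMF, 80 °C) opens the benzylic carbon to give the 3-aryloxy-2-ol silyl ether F15, and Bu4NF returns 8.

Step 24.
- What may go wrong: incomplete cleavage of the secondary alkyl benzyl ether on chroman B at −78 °C, and acid-induced opening or epimerization at C2 of the chromans if the mixture is warmed.
- Fallback, from 33 back to 34: hydrogenolysis (H2, Pd(OH)2 on carbon, THF/MeOH, short contact time), stopped before the tropolone ring is reduced. No new compound is made.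

## Further compounds

F1 | step 22 | 8-[(1R,2S)-1-[3,5-bis(benzyloxy)phenoxy]-3-bromo-2-hydroxypropyl]-3,4,6-tris(benzyloxy)-2-[(2S,3R)-3,5,7-tris(benzyloxy)chroman-2-yl]-5H-benzo[7]annulen-5-one | c1c(OCc2ccccc2)cc(OCc2ccccc2)cc1O[C@H](c1cc(OCc2ccccc2)c(=O)c2c(OCc3ccccc3)c(OCc3ccccc3)c([C@@H]3Oc4cc(OCc5ccccc5)cc(OCc5ccccc5)c4C[C@H]3OCc3ccccc3)cc2c1)[C@H](O)CBr
F0 | step 19 | none | none
F2 | step 20 | 1-[3,4,6-tris(benzyloxy)-5-oxo-2-[(2S,3R)-3,5,7-tris(benzyloxy)chroman-2-yl]-5H-benzo[7]annulen-8-yl]prop-2-en-1-one | C=CC(=O)c1cc(OCc2ccccc2)c(=O)c2c(OCc3ccccc3)c(OCc3ccccc3)c([C@@H]3Oc4cc(OCc5ccccc5)cc(OCc5ccccc5)c4C[C@H]3OCc3ccccc3)cc2c1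
F3 | step 20 | 3,4,6-tris(benzyloxy)-8-[(1R)-1-hydroxyprop-2-en-1-yl]-2-[(2S,3R)-3,5,7-tris(benzyloxy)chroman-2-yl]-5H-benzo[7]annulen-5-one | C=C[C@@H](O)c1cc(OCc2ccccc2)c(=O)c2c(OCc3ccccc3)c(OCc3ccccc3)c([C@@H]3Oc4cc(OCc5ccccc5)cc(OCc5ccccc5)c4C[C@H]3OCc3ccccc3)cc2c1
F4 | step 10 | 2,3-bis(benzyloxy)-5-bromo-4-iodobenzaldehyde | O=Cc1cc(Br)c(I)c(OCc2ccccc2)c1OCc1ccccc1
F5 | step 10 | ethyl (2E)-3-[2,3-bis(benzyloxy)-5-bromo-4-iodophenyl]prop-2-enoate | CCOC(=O)/C=C/c1cc(Br)c(I)c(OCc2ccccc2)c1OCc1ccccc1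
F6 | step 10 | (2E)-3-[2,3-bis(benzyloxy)-5-bromo-4-iodophenyl]prop-2-en-1-ol | OC/C=C/c1cc(Br)c(I)c(OCc2ccccc2)c1OCc1ccccc1
F7 | step 10 | [(2R,3R)-3-[2,3-bis(benzyloxy)-5-bromo-4-iodophenyl]oxiran-2-yl]methanol | OC[C@H]1O[C@@H]1c1cc(Br)c(I)c(OCc2ccccc2)c1OCc1ccccc1
F8 | step 10 | (2R,3S)-3-[3,5-bis(benzyloxy)phenoxy]-3-[2,3-bis(benzyloxy)-5-bromo-4-iodophenyl]propane-1,2-diol | OC[C@@H](O)[C@@H](Oc1cc(OCc2ccccc2)cc(OCc2ccccc2)c1)c1cc(Br)c(I)c(OCc2ccccc2)c1OCc1ccccc1
F9 | step 10 | (2R,3S)-3-[3,5-bis(benzyloxy)phenoxy]-3-[2,3-bis(benzyloxy)-5-bromo-4-iodophenyl]-2-hydroxypropyl 4-methylbenzenesulfonate | Cc1ccc(cc1)S(=O)(=O)OC[C@@H](O)[C@@H](Oc1cc(OCc2ccccc2)cc(OCc2ccccc2)c1)c1cc(Br)c(I)c(OCc2ccccc2)c1OCc1ccccc1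
F10 | step 10 | (2R)-2-[(S)-[3,5-bis(benzyloxy)phenoxy][2,3-bis(benzyloxy)-5-bromo-4-iodophenyl]methyl]oxirane | c1c(OCc2ccccc2)cc(OCc2ccccc2)cc1O[C@@H](c1cc(Br)c(I)c(OCc2ccccc2)c1OCc1ccccc1)[C@H]1CO1
F11 | step 10 | (2S,3R)-5,7-bis(benzyloxy)-2-[2,3-bis(benzyloxy)-5-bromo-4-iodophenyl]chroman-3-ol | Brc1cc([C@@H]2Oc3cc(OCc4ccccc4)cc(OCc4ccccc4)c3C[C@H]2O)c(OCc2ccccc2)c(OCc2ccccc2)c1I
F12 | step 10 | (2S,3R)-3,5,7-tris(benzyloxy)-2-[2,3-bis(benzyloxy)-5-bromo-4-iodophenyl]chroman | Brc1cc([C@@H]2Oc3cc(OCc4ccccc4)cc(OCc4ccccc4)c3C[C@H]2OCc2ccccc2)c(OCc2ccccc2)c(OCc2ccccc2)c1I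
F13 | step 10 | [2,3-bis(benzyloxy)-6-bromo-4-[(2S,3R)-3,5,7-tris(benzyloxy)chroman-2-yl]phenyl]magnesium chloride | Brc1cc([C@@H]2Oc3cc(OCc4ccccc4)cc(OCc4ccccc4)c3C[C@H]2OCc2ccccc2)c(OCc2ccccc2)c(OCc2ccccc2)c1[Mg]Cl
F14 | step 6 | tert-butyl{[(2R,3R)-3-[2,3-bis(benzyloxy)-5-bromophenyl]oxiran-2-yl]methoxy}dimethylsilane | CC(C)(C)[Si](C)(C)OC[C@H]1O[C@@H]1c1cc(Br)cc(OCc2ccccc2)c1OCc1ccccc1
F15 | step 6 | (1S,2R)-1-[3,5-bis(benzyloxy)phenoxy]-1-[2,3-bis(benzyloxy)-5-bromophenyl]-3-[(tert-butyldimethylsilyl)oxy]propan-2-ol | CC(C)(C)[Si](C)(C)OC[C@@H](O)[C@@H](Oc1cc(OCc2ccccc2)cc(OCc2ccccc2)c1)c1cc(Br)cc(OCc2ccccc2)c1OCc1ccccc1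
F0 | step 24 | none | none
A1 | alternative 1 | cis-1,2-dihydronaphthalene-1,2-diol acetonide with 7,8-bis(benzyloxy) and 6-(dimethoxymethyl) groups | CC1(C)O[C@H]2C=Cc3cc(C(OC)OC)c(OCc4ccccc4)c(OCc4ccccc4)c3[C@H]2O1
A2 | alternative 1 | gem-dibromocyclopropane-fused tetralin diol acetonide | CC1(C)O[C@H]2[C@H]3[C@H](C3(Br)Br)c3cc(C(OC)OC)c(OCc4ccccc4)c(OCc4ccccc4)c3[C@H]2O1
A3 | alternative 2 | acyclic diene: aryl 1-hydroxyallyl ketone with an ortho 2-(chroman-A-gallate)allyl group, perbenzylated | C=C[C@H](O)C(=O)c1c(CC(=C)[C@H]2Oc3cc(OCc4ccccc4)cc(OCc4ccccc4)c3C[C@H]2OC(=O)c2cc(OCc3ccccc3)c(OCc3ccccc3)c(OCc3ccccc3)c2)cc([C@@H]2Oc3cc(OCc4ccccc4)cc(OCc4ccccc4)c3C[C@H]2OCc2ccccc2)c(OCc2ccccc2)c1OCc1ccccc1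
A4 | alternative 2 | 6-hydroxy-6,9-dihydro-5H-benzo[7]annulen-5-one carrying both chromans, perbenzylated | O=C1[C@@H](O)C=C([C@H]4Oc5cc(OCc6ccccc6)cc(OCc6ccccc6)c5C[C@H]4OC(=O)c4cc(OCc5ccccc5)c(OCc5ccccc5)c(OCc5ccccc5)c4)Cc2cc([C@@H]4Oc5cc(OCc6ccccc6)cc(OCc6ccccc6)c5C[C@H]4OCc4ccccc4)c(OCc4ccccc4)c(OCc4ccccc4)c21
A5 | alternative 3 | ortho-formyl aryl diazomethyl ketone bearing chroman B, perbenzylated | [N-]=[N+]=CC(=O)c1c(C=O)cc([C@@H]2Oc3cc(OCc4ccccc4)cc(OCc4ccccc4)c3C[C@H]2OCc2ccccc2)c(OCc2ccccc2)c1OCc1ccccc1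
A6 | alternative 3 | (2R,3R)-5,7-bis(benzyloxy)-2-ethynylchroman-3-yl 3,4,5-tris(benzyloxy)benzoate | C#C[C@H]1Oc2cc(OCc3ccccc3)cc(OCc3ccccc3)c2C[C@H]1OC(=O)c1cc(OCc2ccccc2)c(OCc2ccccc2)c(OCc2ccccc2)c1
A7 | alternative 3 | oxygen-bridged benzocycloheptadienone cycloadduct, perbenzylated | O=C1c2c(OCc4ccccc4)c(OCc4ccccc4)c([C@@H]4Oc5cc(OCc6ccccc6)cc(OCc6ccccc6)c5C[C@H]4OCc4ccccc4)cc2[C@H]3O[C@@H]1C=C3[C@H]4Oc5cc(OCc6ccccc6)cc(OCc6ccccc6)c5C[C@H]4OC(=O)c4cc(OCc5ccccc5)c(OCc5ccccc5)c(OCc5ccccc5)c4
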